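**Retrosynthetic overview**
- Target 12 is traced back (debenzylation, N–O cleavage) to alkoxyamine 10. The key cut is the aryl–CH2 bond together with the C4–O bond, made in one three-component radical step from methylene-oxolane 7, arenediazonium salt 9 and the aminoxyl TEMPO.
- Enabling feature: the exocyclic, 1,1-disubstituted C4=CH2 on the oxolane ring. Its free CH2 end takes the aryl radical, and the resulting tertiary ring radical at C4 sits next to C3 (CH2OAc), which shields one face, so oxygen enters anti and sets C4.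
- 7 comes from ring closure C3–C4 by titanium-mediated epoxide opening and 5-exo-dig radical cyclisation of epoxy propargyl ether 5, which sets C3 trans to C2.
- C2 comes from lipase resolution of the vinyl Grignard adduct of O-benzylvanillin 1.
- Ring order: both benzene rings are bought; the oxolane is the only ring made (step 5).

Key step: step 8

Remark: the lipase is assumed to show its usual preference for acylating the (R)-enantiomer of 1-arylprop-2-en-1-ols (aryl large, vinyl medium); 1 and 8 are taken as purchasable.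

**Step 1**
Reactants: 1 4-(benzyloxy)-3-methoxybenzaldehyde
Product: 2 rac-1-[4-(benzyloxy)-3-methoxyphenyl]prop-2-en-1-ol
Conditions: CH2=CHMgBr, THF, 0 °C; aq NH4Cl
Reagents that add atoms: vinylmagnesium bromide, C=C[Mg]Br
Why: Grignard 1,2-addition to the aldehyde; the carbinol centre forms racemic and is resolved in step 2.

**Step 2**
Reactants: 2 rac-1-[4-(benzyloxy)-3-methoxyphenyl]prop-2-en-1-ol
Product: 3 (1S)-1-[4-(benzyloxy)-3-methoxyphenyl]prop-2-en-1-ol
Conditions: immobilised Candida antarctica lipase B, vinyl acetate, MTBE, 30 °C, stopped just past half conversion; chromatography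
Reagents that add atoms: none
Why: Lipase-catalysed kinetic resolution by enantioselective transesterification; the (R)-alcohol should be acetylated and the (S)-alcohol, the future C2 of the oxolane, should remain.

**Step 3**
Reactants: 3 (1S)-1-[4-(benzyloxy)-3-methoxyphenyl]prop-2-en-1-ol
Product: 4 1-(benzyloxy)-2-methoxy-4-[(1S)-1-(prop-2-yn-1-yloxy)prop-2-en-1-yl]benzene
Conditions: NaH, propargyl bromide, TBAI (cat.), THF/DMF, 0 °C to rt
Reagents that add atoms: propargyl bromide, C#CCBr
Why: Williamson ether synthesis at oxygen, so the stereocentre is not touched.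

**Step 4**
Reactants: 4 1-(benzyloxy)-2-methoxy-4-[(1S)-1-(prop-2-yn-1-yloxy)prop-2-en-1-yl]benzene
Product: 5 2-{(R)-[4-(benzyloxy)-3-methoxyphenyl](prop-2-yn-1-yloxy)methyl}oxirane, mixture of epimers at the oxirane carbon
Conditions: mCPBA, NaHCO3, CH2Cl2, rt
Reagents that add atoms: mCPBA, OOC(=O)c1cccc(Cl)c1
Why: Prilezhaev epoxidation of the only alkene (alkyne and arene react more slowly); the oxirane carbon forms as a mixture, which does not matter because it becomes a planar radical in step 5.

**Step 5**
Reactants: 5 2-{(R)-[4-(benzyloxy)-3-methoxyphenyl](prop-2-yn-1-yloxy)methyl}oxirane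
Product: 6 [(2S,3R)-2-[4-(benzyloxy)-3-methoxyphenyl]-4-methylideneoxolan-3-yl]methanol
Conditions: Cp2TiCl2 (2.2 equiv), Zn dust, 1,4-cyclohexadiene, THF, rt; aq NaH2PO4; chromatography
Reagents that add atoms: none
Why: Nugent–RajanBabu epoxide opening by Cp2TiCl (trivalent titanium) gives the secondary radical at C3, which closes the oxolane by 5-exo-dig attack on the alkyne, and the vinyl radical takes hydrogen from cyclohexadiene; C3 is set in the ring closure, where a chair-like transition state with the C2 aryl pseudo-equatorial should favour the 2,3-trans isomer.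

**Step 6**
Reactants: 6 [(2S,3R)-2-[4-(benzyloxy)-3-methoxyphenyl]-4-methylideneoxolan-3-yl]methanol
Product: 7 [(2S,3R)-2-[4-(benzyloxy)-3-methoxyphenyl]-4-methylideneoxolan-3-yl]methyl acetate
Conditions: Ac2O, pyridine, DMAP (cat.), CH2Cl2, 0 °C
Reagents that add atoms: acetic anhydride, CC(=O)OC(C)=O
Why: DMAP-catalysed O-acetylation of the primary alcohol installs the ester of the target, which also serves as the face-shielding group at C3 in step 8.

**Step 7**
Reactants: 8 4-(benzyloxy)-3-methoxyaniline
Product: 9 4-(benzyloxy)-3-methoxybenzenediazonium tetrafluoroborate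
Conditions: NaNO2, aq HBF4, 0 °C; filter, wash with Et2O
Reagents that add atoms: sodium nitrite, [Na+].[O-]N=O; tetrafluoroboric acid, [H+].F[B-](F)(F)F
Why: Diazotisation of the aniline; the tetrafluoroborate should precipitate as a storable aryl radical precursor.

**Step 8**
Reactants: 7 [(2S,3R)-2-[4-(benzyloxy)-3-methoxyphenyl]-4-methylideneoxolan-3-yl]methyl acetate; 9 4-(benzyloxy)-3-methoxybenzenediazonium tetrafluoroborate
Product: 10 {(2S,3R,4S)-2-[4-(benzyloxy)-3-methoxyphenyl]-4-{[4-(benzyloxy)-3-methoxyphenyl]methyl}-4-[(2,2,6,6-tetramethylpiperidin-1-yl)oxy]oxolan-3-yl}methyl acetate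
Conditions: TEMPO, Na, THF (gives TEMPONa), added over 2 h to 7 and 9 (3 equiv) in PhCF3, rt
Reagents that add atoms: TEMPO, CC1(C)CCCC(C)(C)N1[O]
Why: Electron transfer from the aminoxyl anion to 9 releases N2, the aryl radical and the persistent TEMPO radical; the aryl radical adds to the unsubstituted CH2 end of the exocyclic alkene (Meerwein-type addition) to give the tertiary C4 radical, which cross-couples with TEMPO (persistent radical effect). The closest known reaction type is the metal-free radical oxyarylation (carboaminoxylation) of unactivated alkenes with arenediazonium salts and TEMPONa. No ring is closed. The new C4 stereocentre is set in the C–O bond formation: the planar ring radical is flanked by C3, whose acetoxymethyl group shields one face, so the bulky aminoxyl should enter anti to it, placing oxygen trans to CH2OAc and cis to the C2 aryl (4S). The step needs regioselectivity, secured by the 1,1-disubstitution that makes the radical tertiary, and chemoselectivity for addition over hydrogen abstraction at the allylic and benzylic C–H bonds, which rests on the faster addition of aryl radicals to alkenes and on slow generation of the radical from an excess of 9.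

**Step 9**
Reactants: 10 the alkoxyamine acetate from step 8
Product: 11 {(2S,3R,4S)-2-[4-(benzyloxy)-3-methoxyphenyl]-4-{[4-(benzyloxy)-3-methoxyphenyl]methyl}-4-hydroxyoxolan-3-yl}methyl acetate
Conditions: Zn dust, AcOH/THF/H2O, 50 °C
Reagents that add atoms: none
Why: Reductive N–O cleavage of the alkoxyamine by zinc in acetic acid; the C4–O bond is not broken, so the configuration is kept, and the primary acetate should survive the mildly acidic medium.

**Step 10**
Reactants: 11 the di-O-benzyl monoacetate from step 9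
Product: 12 [(2S,3R,4S)-4-hydroxy-2-(4-hydroxy-3-methoxyphenyl)-4-[(4-hydroxy-3-methoxyphenyl)methyl]oxolan-3-yl]methyl acetate (olivil monoacetate)
Conditions: H2 (1 atm), Pd/C, EtOAc, rt, stopped after uptake of two equivalents
Reagents that add atoms: none
Why: Hydrogenolysis of the two aryl benzyl ethers; the acetate and the tertiary alcohol are inert and the ring C2–O bond should react more slowly, so no stereocentre is touched.

**Compound list**
1 | 4-(benzyloxy)-3-methoxybenzaldehyde | COc1cc(C=O)ccc1OCc1ccccc1 | starting material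
2 | rac-1-[4-(benzyloxy)-3-methoxyphenyl]prop-2-en-1-ol | C=CC(O)c1ccc(OCc2ccccc2)c(OC)c1 | intermediate
3 | (1S)-1-[4-(benzyloxy)-3-methoxyphenyl]prop-2-en-1-ol | C=C[C@H](O)c1ccc(OCc2ccccc2)c(OC)c1 | intermediate
4 | 1-(benzyloxy)-2-methoxy-4-[(1S)-1-(prop-2-yn-1-yloxy)prop-2-en-1-yl]benzene | C=C[C@H](OCC#C)c1ccc(OCc2ccccc2)c(OC)c1 | intermediate
5 | 2-{(R)-[4-(benzyloxy)-3-methoxyphenyl](prop-2-yn-1-yloxy)methyl}oxirane, both epimers at the oxirane carbon | C1OC1[C@H](OCC#C)c1ccc(OCc2ccccc2)c(OC)c1 | intermediate
6 | [(2S,3R)-2-[4-(benzyloxy)-3-methoxyphenyl]-4-methylideneoxolan-3-yl]methanol | C=C1CO[C@H](c2ccc(OCc3ccccc3)c(OC)c2)[C@H]1CO | intermediate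
7 | [(2S,3R)-2-[4-(benzyloxy)-3-methoxyphenyl]-4-methylideneoxolan-3-yl]methyl acetate | C=C1CO[C@H](c2ccc(OCc3ccccc3)c(OC)c2)[C@H]1COC(C)=O | intermediate
8 | 4-(benzyloxy)-3-methoxyaniline | COc1cc(N)ccc1OCc1ccccc1 | starting material
9 | 4-(benzyloxy)-3-methoxybenzenediazonium tetrafluoroborate | COc1cc([N+]#N)ccc1OCc1ccccc1.F[B-](F)(F)F | intermediate
10 | {(2S,3R,4S)-2-[4-(benzyloxy)-3-methoxyphenyl]-4-{[4-(benzyloxy)-3-methoxyphenyl]methyl}-4-[(2,2,6,6-tetramethylpiperidin-1-yl)oxy]oxolan-3-yl}methyl acetate | COc1cc(C[C@@]2(ON3C(C)(C)CCCC3(C)C)CO[C@H](c3ccc(OCc4ccccc4)c(OC)c3)[C@H]2COC(C)=O)ccc1OCc1ccccc1 | intermediate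
11 | {(2S,3R,4S)-2-[4-(benzyloxy)-3-methoxyphenyl]-4-{[4-(benzyloxy)-3-methoxyphenyl]methyl}-4-hydroxyoxolan-3-yl}methyl acetate | COc1cc(C[C@@]2(O)CO[C@H](c3ccc(OCc4ccccc4)c(OC)c3)[C@H]2COC(C)=O)ccc1OCc1ccccc1 | intermediate
12 | [(2S,3R,4S)-4-hydroxy-2-(4-hydroxy-3-methoxyphenyl)-4-[(4-hydroxy-3-methoxyphenyl)methyl]oxolan-3-yl]methyl acetate | COc1cc(C[C@@]2(O)CO[C@H](c3ccc(O)c(OC)c3)[C@H]2COC(C)=O)ccc1O | target

**Count**
Total steps: 10. Longest linear sequence: 9 (steps 1–6, 8, 9, 10).

**Steps most likely to fail**

1. Step 8. With the alkene as the limiting partner, aryl radicals may be lost to hydrogen abstraction or to direct capture by the aminoxyl before they add, and capture of the C4 radical may show poor facial selectivity. Fallback, from 7 back to 11 by polar chemistry: the exocyclic alkene of 7 is epoxidised (mCPBA, NaHCO3, CH2Cl2) from the face away from CH2OAc to give [(3R,6S,7R)-6-[4-(benzyloxy)-3-methoxyphenyl]-1,5-dioxaspiro[2.4]heptan-7-yl]methyl acetate F1. This is opened at its CH2 carbon under CuI catalysis (THF, −30 °C) by [4-(benzyloxy)-3-methoxyphenyl]magnesium bromide F2, made from purchased 1-(benzyloxy)-4-bromo-2-methoxybenzene and Mg. The excess Grignard reagent also removes the acetate, so the product is (3S,4R,5S)-5-[4-(benzyloxy)-3-methoxyphenyl]-3-{[4-(benzyloxy)-3-methoxyphenyl]methyl}-4-(hydroxymethyl)oxolan-3-ol F3. Selective acetylation of its primary hydroxyl (Ac2O, pyridine, 0 °C) returns to 11.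

2. Step 5. The radical at C3 may be reduced by a second Cp2TiCl before it cyclises (deoxygenation back to alkene 4), and the trans to cis preference in the ring closure may be low. Fallback, from 4 to 6 without the epoxide: Pd(OAc)2-catalysed borylative cyclisation of the 1,6-enyne 4 with B2pin2 (MeOH, toluene, 50 °C; hydropalladation of the alkyne, insertion of the alkene, C–B bond formation) should give 2-{[(2S,3S)-2-[4-(benzyloxy)-3-methoxyphenyl]-4-methylideneoxolan-3-yl]methyl}-4,4,5,5-tetramethyl-1,3,2-dioxaborolane F4. Oxidation with NaBO3 in THF/H2O returns to 6.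

3. Step 10. Over-reduction may occur: once the para-phenol is unmasked, the benzylic C2–O bond of the ring becomes prone to hydrogenolysis. Fallback, from 11 to 12 without hydrogen: Lewis-acid debenzylation with BCl3 and pentamethylbenzene as cation scavenger in CH2Cl2 at −78 °C, which should leave the acetate and the ring ether intact at that temperature.

**Further compounds**
F1 | step 8 | [(3R,6S,7R)-6-[4-(benzyloxy)-3-methoxyphenyl]-1,5-dioxaspiro[2.4]heptan-7-yl]methyl acetate | C1O[C@@]12CO[C@H](c3ccc(OCc4ccccc4)c(OC)c3)[C@H]2COC(C)=O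
F2 | step 8 | [4-(benzyloxy)-3-methoxyphenyl]magnesium bromide | COc1cc([Mg]Br)ccc1OCc1ccccc1
F3 | step 8 | (3S,4R,5S)-5-[4-(benzyloxy)-3-methoxyphenyl]-3-{[4-(benzyloxy)-3-methoxyphenyl]methyl}-4-(hydroxymethyl)oxolan-3-ol | COc1cc(C[C@@]2(O)CO[C@H](c3ccc(OCc4ccccc4)c(OC)c3)[C@H]2CO)ccc1OCc1ccccc1
F4 | step 5 | 2-{[(2S,3S)-2-[4-(benzyloxy)-3-methoxyphenyl]-4-methylideneoxolan-3-yl]methyl}-4,4,5,5-tetramethyl-1,3,2-dioxaborolane | C=C1CO[C@H](c2ccc(OCc3ccccc3)c(OC)c2)[C@H]1CB1OC(C)(C)C(C)(C)O1
F0 | step 10 | none | none
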